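## Retrosynthetic overview

1. Actephilol C ⇒ its di-O-benzyl ether 35 ⇒ the cis-fused 1,4-dioxane ring (both stereocentres) is opened into the enone half 19 (C3=C4 enol ether) and the ortho-quinone 34, a hetero-Diels–Alder union as presumed in the biosynthesis.
2. Enone half 19 ⇒ ring C opened at C10a–C1 and C4a–C4: Diels–Alder reaction of 1,2-naphthalyne 17 with acyclic diene 6, then loss of Me2NH and the silyl group.
3. Enabling feature: the C4a–C10a bond of the naphthalene is the π-bond of an aryne, and C1–C4 of ring C carry oxygen on C2 and C3 and a heteroatom on C4. This is the pattern of a 1-amino-2-methoxy-3-silyloxy diene whose nucleophilic CMe2 terminus becomes quaternary C1.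
4. Quinone half 34 ⇒ oxygenative demethylation of the 3-methoxyphenanthren-2-ol 33, whose oxygenated ring is built by the same aryne cycloaddition (naphthalyne 31 + diene 23) and aromatises; both naphthalynes come from Dötz benzannulations that place OH and SiMe3 on adjacent carbons.
5. Ring order: second naphthalene ring of each half (Dötz) → ring C of 19 and the oxygenated ring of 33 (aryne Diels–Alder) → dioxane ring → debenzylation.

Key step: step 8

Remark: phenanthrene locants are used for both halves. The sense of induction of the copper bis(oxazoline) catalyst in step 18 cannot be predicted with confidence; the enantiomer of the ligand is chosen to give 35, and the first run would settle the choice.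

## Route

Step 1
Reactants: 1 N,2-dimethoxy-N-methylacetamide; 2 isopropylmagnesium chloride
Product: 3 1-methoxy-3-methylbutan-2-one
Conditions: i-PrMgCl (1.2 equiv), THF, 0 °C; then 1 M HCl
Reagents that add atoms: none
Why: Weinreb ketone synthesis, in which the magnesium chelate of the adduct should survive until work-up so that only one isopropyl group is delivered.

Step 2
Reactants: 3 1-methoxy-3-methylbutan-2-one; 4 N,N-dimethylformamide dimethyl acetal
Product: 5 (1Z)-1-(dimethylamino)-2-methoxy-4-methylpent-1-en-3-one
Conditions: neat 4 (1.5 equiv), 100 °C, methanol distilled off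
Reagents that add atoms: none
Why: Enaminone formation by amide acetal condensation at the only methylene group (the other α-carbon is a methine), which should give the push–pull alkene with nitrogen trans to the carbonyl.

Step 3
Reactants: 5 (1Z)-1-(dimethylamino)-2-methoxy-4-methylpent-1-en-3-one
Product: 6 (1Z)-3-[(tert-butyldimethylsilyl)oxy]-2-methoxy-N,N,4-trimethylpenta-1,3-dien-1-amine
Conditions: KN(SiMe3)2, THF, −78 to −40 °C; t-BuMe2SiCl, −78 °C to rt; filtered under argon, used crude
Reagents that add atoms: tert-butyldimethylsilyl chloride CC(C)(C)[Si](C)(C)Cl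
Why: Kinetic deprotonation of the vinylogous amide at its only enolisable position and O-silylation of the potassium dienolate, the standard preparation of 1-amino-3-silyloxy dienes.

Step 4
Reactants: 7 4-bromo-1-methoxy-2-methylbenzene; 8 hexacarbonylchromium Cr(CO)6
Product: 11 tetramethylammonium pentacarbonyl[(4-methoxy-3-methylphenyl)(oxido)methylidene]chromate, via aryllithium 9 (not isolated), via lithium acylchromate 10 (not isolated)
Conditions: n-BuLi, Et2O, −78 °C; Cr(CO)6, −78 °C to rt; then Me4NBr, H2O, 0 °C
Reagents that add atoms: tetramethylammonium bromide C[N+](C)(C)C.[Br-]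
Why: First half of the Fischer carbene synthesis, in which bromine–lithium exchange and addition of the aryllithium to a carbonyl ligand of zerovalent chromium hexacarbonyl should give the acylchromate, collected as its storable tetramethylammonium salt.

Step 5
Reactants: 11 tetramethylammonium pentacarbonyl[(4-methoxy-3-methylphenyl)(oxido)methylidene]chromate
Product: 13 pentacarbonyl[(benzyloxy)(4-methoxy-3-methylphenyl)methylidene]chromium, via acetoxycarbene complex 12 (not isolated)
Conditions: AcBr, CH2Cl2, −40 °C; then BnOH, −40 to 0 °C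
Reagents that add atoms: benzyl alcohol OCc1ccccc1
Why: O-acylation of the acylchromate gives an acyloxycarbene complex whose acetate should be displaced by benzyl alcohol through addition–elimination at the carbene carbon, the established alkoxy-exchange route to alkoxycarbene complexes.

Step 6
Reactants: 13 pentacarbonyl[(benzyloxy)(4-methoxy-3-methylphenyl)methylidene]chromium; 14 ethynyltrimethylsilane
Product: 15 4-(benzyloxy)-7-methoxy-6-methyl-2-(trimethylsilyl)naphthalen-1-ol
Conditions: 14 (2 equiv), THF, 50 °C; then air, rt, filtration through silica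
Reagents that add atoms: none
Why: Dötz benzannulation, in which alkyne and one CO ligand are joined to the aryl carbene with the silyl-bearing alkyne carbon next to the new hydroxyl carbon and ring closure at the aryl ortho carbon remote from the methyl group.

Step 7
Reactants: 15 4-(benzyloxy)-7-methoxy-6-methyl-2-(trimethylsilyl)naphthalen-1-ol
Product: 16 4-(benzyloxy)-7-methoxy-6-methyl-2-(trimethylsilyl)naphthalen-1-yl trifluoromethanesulfonate
Conditions: (CF3SO2)2O, pyridine, CH2Cl2, 0 °C
Reagents that add atoms: trifluoromethanesulfonic anhydride O=S(=O)(OS(=O)(=O)C(F)(F)F)C(F)(F)F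
Why: O-sulfonylation of the naphthol should give the ortho-silylaryl triflate, the standard fluoride-triggered aryne precursor.

Step 8
Reactants: 16 4-(benzyloxy)-7-methoxy-6-methyl-2-(trimethylsilyl)naphthalen-1-yl trifluoromethanesulfonate; 6 (1Z)-3-[(tert-butyldimethylsilyl)oxy]-2-methoxy-N,N,4-trimethylpenta-1,3-dien-1-amine
Product: 19 9-(benzyloxy)-3,6-dimethoxy-1,1,7-trimethylphenanthren-2(1H)-one, via naphthalyne 17 (not isolated), via amino silyl enol ether cycloadduct 18 (not isolated)
Conditions: 6 (2.5 equiv), CsF (3 equiv), MeCN–toluene (1:1), rt; then 1 M HCl, THF, 0 °C to rt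
Reagents that add atoms: none
Why: Fluoride removes the trimethylsilyl group of 16 and expels triflate to give naphthalyne 17, whose strained in-plane π-bond (the future C4a–C10a bond) should take up diene 6 in an asynchronous Diels–Alder reaction: the gem-dimethyl terminus, the most nucleophilic carbon of the diene, bonds to the β-carbon of the aryne (C10a) and the amino-bearing terminus to the α-carbon (C4a). The closest known reaction type is the aryne Diels–Alder reaction of acyclic dienes, including 1-hetero-3-silyloxy dienes, followed by the acid-induced loss of amine and silyl group that is standard for amino-silyloxy diene adducts. Ring C is closed by intermolecular [4+2] cycloaddition, both C–C bonds being made on one face of the cisoid diene. The only new stereocentre (C4 of 18) forms as a racemate and is erased when dimethylamine is eliminated, so no stereocontrol is needed. The step needs regioselectivity (C1 next to C10a) and chemoselectivity ([4+2] over ene and [2+2] paths). The first is secured by matching the bulky, nucleophilic CMe2 terminus with the aryne carbon that is more electrophilic and remote from the peri C5–H; the second by the 2-methoxy group, whose clash with the cis methyl of the CMe2 terminus disfavours the transoid conformer and keeps the diene cisoid.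

Step 9
Reactants: 1 N,2-dimethoxy-N-methylacetamide; 20 ethylmagnesium bromide
Product: 21 1-methoxybutan-2-one
Conditions: EtMgBr (1.2 equiv), THF, 0 °C; then 1 M HCl
Reagents that add atoms: none
Why: Weinreb ketone synthesis as in step 1.

Step 10
Reactants: 21 1-methoxybutan-2-one; 4 N,N-dimethylformamide dimethyl acetal
Product: 22 (1Z)-1-(dimethylamino)-2-methoxypent-1-en-3-one
Conditions: neat 4 (1.5 equiv), 90 °C, methanol distilled off
Reagents that add atoms: none
Why: Amide acetal condensation, expected at the methoxy-bearing methylene because it is the more acidic of the two α-methylene groups (as with methoxyacetone), with any regioisomer removed by distillation.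

Step 11
Reactants: 22 (1Z)-1-(dimethylamino)-2-methoxypent-1-en-3-one
Product: 23 (1Z,3Z)-3-[(tert-butyldimethylsilyl)oxy]-2-methoxy-N,N-dimethylpenta-1,3-dien-1-amine
Conditions: KN(SiMe3)2, THF, −78 °C; t-BuMe2SiCl, −78 °C to rt; filtered under argon, used crude
Reagents that add atoms: tert-butyldimethylsilyl chloride CC(C)(C)[Si](C)(C)Cl
Why: Dienolate O-silylation as in step 3, where the potassium enolate of the ethyl ketone should form mainly with Z geometry, which puts hydrogen rather than methyl on the inside of the cisoid diene.

Step 12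
Reactants: 24 4-bromo-2-methylphenol
Product: 25 1-(benzyloxy)-4-bromo-2-methylbenzene
Conditions: BnBr, K2CO3, DMF, rt
Reagents that add atoms: benzyl bromide BrCc1ccccc1
Why: Williamson ether synthesis on the phenoxide.

Step 13
Reactants: 25 1-(benzyloxy)-4-bromo-2-methylbenzene; 8 hexacarbonylchromium Cr(CO)6
Product: 28 pentacarbonyl{[4-(benzyloxy)-3-methylphenyl](methoxy)methylidene}chromium, via aryllithium 26 (not isolated), via lithium acylchromate 27 (not isolated)
Conditions: n-BuLi, Et2O, −78 °C; Cr(CO)6, −78 °C to rt; solvent exchange; Me3OBF4, CH2Cl2, 0 °C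
Reagents that add atoms: trimethyloxonium tetrafluoroborate C[O+](C)C.F[B-](F)(F)F
Why: Fischer carbene synthesis, in which the aryllithium adds to a carbonyl ligand of zerovalent chromium hexacarbonyl and the acylchromate oxygen is methylated by the oxonium salt.

Step 14
Reactants: 28 pentacarbonyl{[4-(benzyloxy)-3-methylphenyl](methoxy)methylidene}chromium; 14 ethynyltrimethylsilane
Product: 29 7-(benzyloxy)-4-methoxy-6-methyl-2-(trimethylsilyl)naphthalen-1-ol
Conditions: 14 (2 equiv), THF, 50 °C; then air, rt, filtration through silica
Reagents that add atoms: none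
Why: Dötz benzannulation as in step 6, with the silyl-bearing alkyne carbon next to the new hydroxyl carbon and closure at the aryl ortho carbon away from the methyl group.

Step 15
Reactants: 29 7-(benzyloxy)-4-methoxy-6-methyl-2-(trimethylsilyl)naphthalen-1-ol
Product: 30 7-(benzyloxy)-4-methoxy-6-methyl-2-(trimethylsilyl)naphthalen-1-yl trifluoromethanesulfonate
Conditions: (CF3SO2)2O, pyridine, CH2Cl2, 0 °C
Reagents that add atoms: trifluoromethanesulfonic anhydride O=S(=O)(OS(=O)(=O)C(F)(F)F)C(F)(F)F
Why: O-sulfonylation to the ortho-silylaryl triflate as in step 7.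

Step 16
Reactants: 30 7-(benzyloxy)-4-methoxy-6-methyl-2-(trimethylsilyl)naphthalen-1-yl trifluoromethanesulfonate; 23 (1Z,3Z)-3-[(tert-butyldimethylsilyl)oxy]-2-methoxy-N,N-dimethylpenta-1,3-dien-1-amine
Product: 33 6-(benzyloxy)-3,9-dimethoxy-1,7-dimethylphenanthren-2-ol, via naphthalyne 31 (not isolated), via amino silyl enol ether cycloadduct 32 (not isolated)
Conditions: 23 (2.5 equiv), CsF (3 equiv), MeCN–toluene (1:1), rt; then 1 M HCl, THF, 0 °C to rt
Reagents that add atoms: none
Why: Same aryne Diels–Alder reaction as in step 8 (methyl-bearing nucleophilic terminus to the aryne β-carbon, the future C10a), after which loss of dimethylamine and the silyl group gives a 1H-phenanthren-2-one that tautomerises to the phenol, so the C1 and C4 stereocentres of 32 disappear.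

Step 17
Reactants: 33 6-(benzyloxy)-3,9-dimethoxy-1,7-dimethylphenanthren-2-ol
Product: 34 6-(benzyloxy)-9-methoxy-1,7-dimethylphenanthrene-2,3-dione
Conditions: stabilised IBX (1.2 equiv), THF, rt, dark; cold aqueous NaHCO3 wash, dried over MgSO4, concentrated at 0 °C, taken up in CH2Cl2 and used at once
Reagents that add atoms: 2-iodoxybenzoic acid O=C1OI(=O)(O)c2ccccc12
Why: Oxygenative demethylation of a 2-methoxyphenol, in which the aryloxy derivative of pentavalent iodine delivers oxygen to the methoxy-bearing ortho carbon and methanol is lost to give the ortho-quinone, which is freed from the acidic iodine by-products by the bicarbonate wash and carried straight into the cycloaddition.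

Step 18
Reactants: 34 6-(benzyloxy)-9-methoxy-1,7-dimethylphenanthrene-2,3-dione; 19 9-(benzyloxy)-3,6-dimethoxy-1,1,7-trimethylphenanthren-2(1H)-one
Product: 35 di-O-benzyl actephilol C (3S,4S)
Conditions: 34 in CH2Cl2 added slowly to 19 (1.2 equiv), Cu(OTf)2 (10 mol %), 2,2'-(propane-2,2-diyl)bis(4-tert-butyl-4,5-dihydro-1,3-oxazole) (11 mol %, used as whichever enantiomer delivers (3S,4S)-35), 4 Å molecular sieves, CH2Cl2, −40 °C
Reagents that add atoms: none
Why: Proposed new method: the ortho-quinone 34, a 1,2-dicarbonyl heterodiene, should chelate the divalent copper bis(oxazoline) complex through both oxygens and take up the C3=C4 enol ether of 19 in an inverse-electron-demand hetero-Diels–Alder reaction; C3 of 19 (made nucleophilic by the para-benzyloxynaphthyl group acting through C4) should attack the oxygen on C2 of 34 because the C3 carbonyl is the better acceptor (the C2 carbonyl is a doubly vinylogous ester of the 9-methoxy group), and the copper-bound aryloxide then closes on benzylic C4 from the same face, so both C–O bonds are syn and the dioxane is cis-fused (3-OMe and 4-H cis); because the two quinone oxygens are differentiated in this way, the C2-symmetric ligand shields one face of the bound quinone for this orientation and should set C3 and C4 as (S,S); the closest known reaction types are the uncatalysed [4+2] cycloadditions of ortho-quinones with enol ethers and styrenes to 1,4-benzodioxanes, the copper bis(oxazoline)-catalysed enantioselective inverse-demand hetero-Diels–Alder reactions of chelating 1-oxadienes with enol ethers, and the Lewis-acid-assisted enantioselective cycloadditions of ortho-quinones with ketene enolates.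

Step 19
Reactants: 35 di-O-benzyl actephilol C (3S,4S)
Product: 36 actephilol C
Conditions: H2 (1 atm), 10% Pd/C, EtOAc, rt
Reagents that add atoms: none
Why: Catalytic hydrogenolysis of the two aryl benzyl ethers, which should leave the cyclic benzylic aryl ether at C4, the hindered ketone and the ketal untouched and affects no stereocentre.

## Compound list

1 | N,2-dimethoxy-N-methylacetamide | COCC(=O)N(C)OC | starting material
2 | isopropylmagnesium chloride | CC(C)[Mg]Cl | starting material
3 | 1-methoxy-3-methylbutan-2-one | COCC(=O)C(C)C | intermediate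
4 | N,N-dimethylformamide dimethyl acetal | COC(OC)N(C)C | starting material
5 | (1Z)-1-(dimethylamino)-2-methoxy-4-methylpent-1-en-3-one | CC(C)C(=O)/C(OC)=C/N(C)C | intermediate
6 | (1Z)-3-[(tert-butyldimethylsilyl)oxy]-2-methoxy-N,N,4-trimethylpenta-1,3-dien-1-amine | CC(C)=C(O[Si](C)(C)C(C)(C)C)/C(OC)=C/N(C)C | intermediate
7 | 4-bromo-1-methoxy-2-methylbenzene | COc1ccc(Br)cc1C | starting material
8 | hexacarbonylchromium Cr(CO)6 | O=C=[Cr](=C=O)(=C=O)(=C=O)(=C=O)=C=O | starting material
9 | (4-methoxy-3-methylphenyl)lithium | [Li]c1ccc(OC)c(C)c1 | intermediate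
10 | lithium pentacarbonyl[(4-methoxy-3-methylphenyl)(oxido)methylidene]chromate | [Li+].[O-]C(c1ccc(OC)c(C)c1)=[Cr](=C=O)(=C=O)(=C=O)(=C=O)=C=O | intermediate
11 | tetramethylammonium pentacarbonyl[(4-methoxy-3-methylphenyl)(oxido)methylidene]chromate | C[N+](C)(C)C.[O-]C(c1ccc(OC)c(C)c1)=[Cr](=C=O)(=C=O)(=C=O)(=C=O)=C=O | intermediate
12 | pentacarbonyl[(acetyloxy)(4-methoxy-3-methylphenyl)methylidene]chromium | CC(=O)OC(c1ccc(OC)c(C)c1)=[Cr](=C=O)(=C=O)(=C=O)(=C=O)=C=O | intermediate
13 | pentacarbonyl[(benzyloxy)(4-methoxy-3-methylphenyl)methylidene]chromium | COc1ccc(cc1C)C(OCc1ccccc1)=[Cr](=C=O)(=C=O)(=C=O)(=C=O)=C=O | intermediate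
14 | ethynyltrimethylsilane | C#C[Si](C)(C)C | starting material
15 | 4-(benzyloxy)-7-methoxy-6-methyl-2-(trimethylsilyl)naphthalen-1-ol | COc1cc2c(O)c([Si](C)(C)C)cc(OCc3ccccc3)c2cc1C | intermediate
16 | 4-(benzyloxy)-7-methoxy-6-methyl-2-(trimethylsilyl)naphthalen-1-yl trifluoromethanesulfonate | COc1cc2c(OS(=O)(=O)C(F)(F)F)c([Si](C)(C)C)cc(OCc3ccccc3)c2cc1C | intermediate
17 | 4-(benzyloxy)-7-methoxy-6-methyl-1,2-didehydronaphthalene (1,2-naphthalyne) | COC1=CC2=C(C=C1C)C(OCc1ccccc1)=CC#C2 | intermediate
18 | 9-(benzyloxy)-2-[(tert-butyldimethylsilyl)oxy]-3,6-dimethoxy-N,N,1,1,7-pentamethyl-1,4-dihydrophenanthren-4-amine (racemic at C4) | COc1cc2c3c(cc(OCc4ccccc4)c2cc1C)C(C)(C)C(O[Si](C)(C)C(C)(C)C)=C(OC)C3N(C)C | intermediate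
19 | 9-(benzyloxy)-3,6-dimethoxy-1,1,7-trimethylphenanthren-2(1H)-one | COc1cc2c3c(cc(OCc4ccccc4)c2cc1C)C(C)(C)C(=O)C(OC)=C3 | intermediate
20 | ethylmagnesium bromide | CC[Mg]Br | starting material
21 | 1-methoxybutan-2-one | CCC(=O)COC | intermediate
22 | (1Z)-1-(dimethylamino)-2-methoxypent-1-en-3-one | CCC(=O)/C(OC)=C/N(C)C | intermediate
23 | (1Z,3Z)-3-[(tert-butyldimethylsilyl)oxy]-2-methoxy-N,N-dimethylpenta-1,3-dien-1-amine | C/C=C(/C(OC)=C/N(C)C)O[Si](C)(C)C(C)(C)C | intermediate
24 | 4-bromo-2-methylphenol | Cc1cc(Br)ccc1O | starting material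
25 | 1-(benzyloxy)-4-bromo-2-methylbenzene | Cc1cc(Br)ccc1OCc1ccccc1 | intermediate
26 | [4-(benzyloxy)-3-methylphenyl]lithium | [Li]c1ccc(OCc2ccccc2)c(C)c1 | intermediate
27 | lithium pentacarbonyl{[4-(benzyloxy)-3-methylphenyl](oxido)methylidene}chromate | [Li+].[O-]C(c1ccc(OCc2ccccc2)c(C)c1)=[Cr](=C=O)(=C=O)(=C=O)(=C=O)=C=O | intermediate
28 | pentacarbonyl{[4-(benzyloxy)-3-methylphenyl](methoxy)methylidene}chromium | COC(c1ccc(OCc2ccccc2)c(C)c1)=[Cr](=C=O)(=C=O)(=C=O)(=C=O)=C=O | intermediate
29 | 7-(benzyloxy)-4-methoxy-6-methyl-2-(trimethylsilyl)naphthalen-1-ol | COc1cc([Si](C)(C)C)c(O)c2cc(OCc3ccccc3)c(C)cc12 | intermediate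
30 | 7-(benzyloxy)-4-methoxy-6-methyl-2-(trimethylsilyl)naphthalen-1-yl trifluoromethanesulfonate | COc1cc([Si](C)(C)C)c(OS(=O)(=O)C(F)(F)F)c2cc(OCc3ccccc3)c(C)cc12 | intermediate
31 | 7-(benzyloxy)-4-methoxy-6-methyl-1,2-didehydronaphthalene (1,2-naphthalyne) | COC1=CC#CC2=C1C=C(C)C(OCc1ccccc1)=C2 | intermediate
32 | 6-(benzyloxy)-2-[(tert-butyldimethylsilyl)oxy]-3,9-dimethoxy-N,N,1,7-tetramethyl-1,4-dihydrophenanthren-4-amine (mixture of stereoisomers at C1 and C4) | CN(C)C1C(OC)=C(O[Si](C)(C)C(C)(C)C)C(C)c2cc(OC)c3cc(C)c(OCc4ccccc4)cc3c21 | intermediate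
33 | 6-(benzyloxy)-3,9-dimethoxy-1,7-dimethylphenanthren-2-ol | COc1cc2c(cc(OC)c3cc(C)c(OCc4ccccc4)cc32)c(C)c1O | intermediate
34 | 6-(benzyloxy)-9-methoxy-1,7-dimethylphenanthrene-2,3-dione | CC1=C2C=C(OC)c3cc(C)c(OCc4ccccc4)cc3C2=CC(=O)C1=O | intermediate
35 | di-O-benzyl actephilol C: benzyl on the C9 oxygen of the dihydrophenanthrenone half and on the C6 oxygen of the phenanthrene half; ketal carbon C3 (S), benzylic O–CH carbon C4 (S), 3-OMe and 4-H cis | COc1cc2c3c(cc(OCc6ccccc6)c2cc1C)C(C)(C)C(=O)[C@@]1(OC)Oc2c(cc4c(cc(OC)c5cc(C)c(OCc6ccccc6)cc54)c2C)O[C@@H]31 | intermediate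
36 | actephilol C: 9-hydroxy-3,6-dimethoxy-1,1,7-trimethyl-3,4-dihydrophenanthren-2(1H)-one whose C3 and C4 are bridged as a cis-fused 1,4-dioxane by O2 (to C3) and O3 (to C4) of 6-hydroxy-9-methoxy-1,7-dimethylphenanthrene-2,3-diol; (3S,4S) | COc1cc2c3c(cc(O)c2cc1C)C(C)(C)C(=O)[C@@]1(OC)Oc2c(cc4c(cc(OC)c5cc(C)c(O)cc54)c2C)O[C@@H]31 | target

## Summary and risks

Total step count: 19. Longest linear sequence: 8 steps (steps 12, 13, 14, 15, 16, 17, 18, 19).

Steps most likely to fail:

1. Step 18 (proposed new method). What may go wrong: poor facial selectivity at the copper-bound quinone, so that the adduct forms with low enantiomeric excess, or decay of the quinone (dimerisation, tautomerisation to a quinone methide) faster than its cycloaddition at low temperature. Fallback with known chemistry, setting out from 34 and 19: the two are stirred in toluene at room temperature without any catalyst, with 19 in threefold excess so that the quinone is consumed quickly. This is the uncatalysed [4+2] cycloaddition of ortho-quinones with enol ethers and styrenes that gives 2,3-dihydro-1,4-benzodioxines. It should give the cis-fused adduct as a racemate, that is 35 together with the (3R,4R) enantiomer of di-O-benzyl actephilol C F1. The enantiomers are separated by preparative HPLC on an amylose carbamate chiral stationary phase, and the route is rejoined at 35.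

2. Step 8 (key step). What may go wrong: the aryne may react with the fully substituted diene terminus by an ene or stepwise path, or through the transoid conformer, so that only the first C–C bond forms or the regiochemistry erodes. Fallback, setting out from 16 and 5: the enaminone 5 is deprotonated with KN(SiMe3)2 in THF and arylated in the same flask by the aryne released from 16 (CsF, 18-crown-6). This is the known C-arylation of ketone enolates by arynes, at the aryne β-carbon, and should give the open-chain 4-aryl enaminone F2. The second bond is then closed separately by acid (CF3CO2H, 1,2-dichloroethane, 60 °C): the protonated enaminone is attacked by the naphthalene α-carbon para to the benzyloxy group (intramolecular Friedel–Crafts cyclisation) and dimethylamine is lost. The route is rejoined at 19.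

3. Step 6 (the same applies to step 14). What may go wrong: loss of the trimethylsilyl group, or its migration from carbon to oxygen, during benzannulation and decomplexation, which would leave no ortho C–Si bond for aryne generation. Fallback, setting out from 13 and 14: the benzannulation is run as before but the crude product is treated with Bu4NF so that all silicon is removed, giving the silicon-free naphthol F3. Ortho-bromination (N-bromosuccinimide, i-Pr2NH cat., CH2Cl2, −78 °C) gives the 2-bromonaphthol F4. O-Silylation with (Me3Si)2NH gives the silyl ether F5. Bromine–lithium exchange (n-BuLi, THF, −78 °C) then triggers the retro-Brook oxygen-to-carbon silyl shift to the lithium naphthoxide F6, which is triflated in the same flask with (CF3SO2)2O. The route is rejoined at 16.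

## Further compounds

F1 | step 18 | (3R,4R) enantiomer of di-O-benzyl actephilol C | COc1cc2c3c(cc(OCc6ccccc6)c2cc1C)C(C)(C)C(=O)[C@]1(OC)Oc2c(cc4c(cc(OC)c5cc(C)c(OCc6ccccc6)cc54)c2C)O[C@H]31
F2 | step 8 | (1Z)-4-[4-(benzyloxy)-7-methoxy-6-methylnaphthalen-2-yl]-1-(dimethylamino)-2-methoxy-4-methylpent-1-en-3-one | COc1cc2cc(cc(OCc3ccccc3)c2cc1C)C(C)(C)C(=O)/C(OC)=C/N(C)C
F3 | step 6 | 4-(benzyloxy)-7-methoxy-6-methylnaphthalen-1-ol | COc1cc2c(O)ccc(OCc3ccccc3)c2cc1C
F4 | step 6 | 4-(benzyloxy)-2-bromo-7-methoxy-6-methylnaphthalen-1-ol | COc1cc2c(O)c(Br)cc(OCc3ccccc3)c2cc1C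
F5 | step 6 | {[4-(benzyloxy)-2-bromo-7-methoxy-6-methylnaphthalen-1-yl]oxy}trimethylsilane | COc1cc2c(O[Si](C)(C)C)c(Br)cc(OCc3ccccc3)c2cc1C
F6 | step 6 | lithium 4-(benzyloxy)-7-methoxy-6-methyl-2-(trimethylsilyl)naphthalen-1-olate | [Li+].[O-]c1c([Si](C)(C)C)cc(OCc2ccccc2)c2cc(C)c(OC)cc12
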